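The route rests on disconnecting the bond from ring carbon C1 to its hydroxymethyl carbon, which traces the six-membered ring back to dearomatised p-cresol. The key step exploits two features: the C6 methyl carbinol lies para to trigonal C3, and the hydroxymethyl carbon on C1 is cis to the C6 oxygen. A chiral carbene-catalysed intramolecular Stetter reaction of an aldehyde tethered to that oxygen desymmetrises the cyclohexadienone, closes a cis-fused oxolanone and sets C1 and C6 in one operation. Its precursor is the achiral quinol ether 2-[(1-methyl-4-oxocyclohexa-2,5-dien-1-yl)oxy]acetaldehyde, made from p-cresol and ethylene glycol in two steps.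

Key step: step 3

Remark: the ring is numbered C1 (quaternary), C2, C3 (ketone or alkylidene carbon), C4, C5, C6 (methyl carbinol) in every intermediate; "homofarnesyl" is (3E,7E)-4,8,12-trimethyltrideca-3,7,11-trien-1-yl. Assumption: the catalyst antipode used is the one that gives (3aS,7aR)-5, which corresponds to the (1R,2S,6R) target.

Step 1
Reactants: 1 p-cresol; 2 ethylene glycol
Product: 3 4-(2-hydroxyethoxy)-4-methylcyclohexa-2,5-dien-1-one
Conditions: PhI(OAc)2, ethylene glycol (excess)/CH2Cl2, 0 to 23 °C
Reagents that add atoms: none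
Why: Oxidative dearomatisation of a para-alkyl phenol with PhI(OAc)2 gives a phenoxenium-type species that the glycol, present in excess, traps at the methyl-bearing para carbon, a standard entry to 4-alkoxy-4-alkylcyclohexadienones.

Step 2
Reactants: 3 4-(2-hydroxyethoxy)-4-methylcyclohexa-2,5-dien-1-one
Product: 4 2-[(1-methyl-4-oxocyclohexa-2,5-dien-1-yl)oxy]acetaldehyde
Conditions: Dess–Martin periodinane, NaHCO3, CH2Cl2, 0 to 23 °C
Reagents that add atoms: none
Why: Dess–Martin oxidation should convert the primary alcohol to the aldehyde under buffered, neutral conditions that leave the dienone untouched.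

Step 3
Reactants: 4 2-[(1-methyl-4-oxocyclohexa-2,5-dien-1-yl)oxy]acetaldehyde
Product: 5 (3aS,7aR)-7a-methyl-3a,4-dihydro-1-benzofuran-3,5(2H,7aH)-dione (cis-fused)
Conditions: (5aS,10bR)- or (5aR,10bS)-5a,10b-dihydro-2-(4-methoxyphenyl)-4H,6H-indeno[2,1-b][1,2,4]triazolo[4,3-d][1,4]oxazinium tetrafluoroborate (10 mol %, antipode as assumed above), KN(SiMe3)2 (10 mol %), toluene, 23 °C
Reagents that add atoms: none
Why: The base frees the triazolylidene carbene, which adds to the aldehyde and, after proton transfer, forms a nucleophilic enaminol that attacks the β-carbon of one of the two enantiotopic enone arms; a second proton transfer then expels the catalyst (intramolecular Stetter reaction). The closest known reaction type is the carbene-catalysed enantioselective Stetter desymmetrisation of 4-alkyl-4-alkoxycyclohexa-2,5-dienones to hydrobenzofuranones. The oxolanone ring closes in the 5-exo-trig mode. The relative configuration (acyl carbon on C1 cis to the C6 oxygen) is fixed by the two-atom O–CH2 tether, which can only span a cis ring fusion, and the absolute configuration at both centres is set by the aminoindanol backbone of the catalyst, which selects one enone arm. The only selectivity the step needs is between enantiotopic groups; the substrate secures everything else, since the dienone offers two identical acceptors, the aldehyde is the only site the carbene can activate, and the fully substituted C6 prevents rearomatisation by simple enolisation.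

Step 4
Reactants: 5 (3aS,7aR)-7a-methyl-3a,4-dihydro-1-benzofuran-3,5(2H,7aH)-dione
Product: 6 (4aS,8aR)-8a-methyl-4a,5-dihydro-4H-1,3-benzodioxine-4,6(8aH)-dione (cis-fused 1,3-dioxan-4-one)
Conditions: mCPBA, NaHCO3, CH2Cl2, 0 to 23 °C
Reagents that add atoms: mCPBA, O=C(OO)c1cccc(Cl)c1
Why: Baeyer–Villiger oxidation should occur at the saturated, inductively activated oxolan-3-one and not at the conjugated ketone, with the oxygen-bearing CH2 migrating in preference to the ring-fusion methine because the ether oxygen stabilises the migrating carbon, so the C1–carbonyl bond made in step 3 is kept.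

Step 5
Reactants: 6 (4aS,8aR)-8a-methyl-4a,5-dihydro-4H-1,3-benzodioxine-4,6(8aH)-dione
Product: 7 (4aS,6R,8aR)-6-hydroxy-8a-methyl-4a,5,6,8a-tetrahydro-4H-1,3-benzodioxin-4-one (hydroxyl on C3 cis to the dioxanone ring)
Conditions: NaBH4, CeCl3·7H2O, MeOH, −78 °C; crude product taken on at once
Reagents that add atoms: none
Why: Luche reduction should give clean 1,2-reduction of the enone at low temperature without touching the lactone, hydride entering from the convex face (that of the C1 hydrogen and C6 methyl) so that the temporary C3 hydroxyl lies on the lower face.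

Step 6
Reactants: 7 (4aS,6R,8aR)-6-hydroxy-8a-methyl-4a,5,6,8a-tetrahydro-4H-1,3-benzodioxin-4-one
Product: 8 (4aS,6R,8aR)-6-[(tert-butyldimethylsilyl)oxy]-8a-methyl-4a,5,6,8a-tetrahydro-4H-1,3-benzodioxin-4-one
Conditions: TBSCl, imidazole, DMF, 0 to 23 °C
Reagents that add atoms: tert-butyldimethylsilyl chloride, CC(C)(C)[Si](C)(C)Cl
Why: Silyl ether formation masks the allylic alcohol (which could otherwise attack the lactone) and leaves the C1 hydrogen as the only acidic site for the next main-line step.

Step 7
Reactants: 9 (2E,6E)-farnesol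
Product: 10 (2E,6E)-farnesal
Conditions: MnO2, CH2Cl2, 23 °C
Reagents that add atoms: none
Why: MnO2 oxidises the allylic alcohol selectively and should not scramble the 2E double bond.

Step 8
Reactants: 10 (2E,6E)-farnesal
Product: 11 (3E,7E)-4,8,12-trimethyltrideca-1,3,7,11-tetraene
Conditions: Ph3PCH3Br, KOt-Bu, THF, 0 to 23 °C
Reagents that add atoms: methyltriphenylphosphonium bromide, C[P+](c1ccccc1)(c1ccccc1)c1ccccc1.[Br-]
Why: Wittig methylenation of the enal adds the sixteenth carbon as a terminal vinyl group without involving the trisubstituted double bonds.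

Step 9
Reactants: 11 (3E,7E)-4,8,12-trimethyltrideca-1,3,7,11-tetraene
Product: 13 (3E,7E)-4,8,12-trimethyltrideca-3,7,11-trien-1-ol (homofarnesol), via dialkylborane adduct 12 (not isolated)
Conditions: disiamylborane (from BH3·SMe2 and 2-methylbut-2-ene), THF, 0 °C; then NaOH, H2O2
Reagents that add atoms: hydrogen peroxide, OO
Why: Hydroboration–oxidation with the bulky dialkylborane should take place only at the monosubstituted terminal double bond of the diene and place boron on the end carbon, a known way to homologate allylic terpenols to homoallylic alcohols.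

Step 10
Reactants: 13 (3E,7E)-4,8,12-trimethyltrideca-3,7,11-trien-1-ol
Product: 14 (3E,7E)-1-iodo-4,8,12-trimethyltrideca-3,7,11-triene (homofarnesyl iodide)
Conditions: I2, PPh3, imidazole, CH2Cl2, 0 °C
Reagents that add atoms: iodine, II
Why: Appel-type iodination converts the primary homoallylic alcohol to the iodide by SN2 displacement, with no allylic transposition possible.

Step 11
Reactants: 8 (4aS,6R,8aR)-6-[(tert-butyldimethylsilyl)oxy]-8a-methyl-4a,5,6,8a-tetrahydro-4H-1,3-benzodioxin-4-one; 14 homofarnesyl iodide
Product: 16 cis-fused 6-silyloxy-8a-methyl-4a-homofarnesyl-4a,5,6,8a-tetrahydro-4H-1,3-benzodioxin-4-one (chain on C1 cis to the C6 methyl), via lithium enolate 15 (not isolated)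
Conditions: LiN(i-Pr)2, THF, −78 °C; then 14, DMPU, −78 to −45 °C
Reagents that add atoms: none
Why: Alkylation of a bicyclic 1,3-dioxan-4-one enolate (the cyclic counterpart of the Fráter–Seebach alkylation, in which the ring holds the β C–O bond near the enolate plane and so slows β-elimination) should place the chain on the convex upper face cis to the C6 methyl, because that keeps the dioxanone cis-fused and the lower face is screened by the pseudoaxial C3 silyloxy group, thereby fixing quaternary C1 with its carbonyl carbon cis to the C6 oxygen.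

Step 12
Reactants: 16 cis-fused 4a-homofarnesyl dioxanone
Product: 17 silyloxy diol (C1: CH2OH and homofarnesyl; C3: OTBS; C4=C5; C6: methyl carbinol; CH2OH cis to both oxygens)
Conditions: LiAlH4, THF, 0 to 23 °C
Reagents that add atoms: none
Why: Hydride reduction of the acylal lactone gives the primary alcohol and frees the C6 tertiary alkoxide, the former tether carbon leaving as formaldehyde that is reduced to methanol.

Step 13
Reactants: 17 silyloxy diol
Product: 18 acetonide of 17 (2,2-dimethyl-1,3-dioxane spanning the C1 CH2O arm and the C6 oxygen)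
Conditions: 2,2-dimethoxypropane, pyridinium p-toluenesulfonate (cat.), CH2Cl2, 23 °C
Reagents that add atoms: 2,2-dimethoxypropane, COC(C)(C)OC
Why: Acid-catalysed acetal exchange ties the 1,3-related primary and tertiary hydroxyls into a six-membered acetonide, protecting both in one operation under conditions the silyl ether should survive.

Step 14
Reactants: 18 acetonide silyl ether
Product: 19 acetonide allylic alcohol (free C3 hydroxyl)
Conditions: Bu4NF, THF, 0 to 23 °C
Reagents that add atoms: none
Why: Fluoride-mediated desilylation frees the allylic alcohol and is inert toward the acetonide and the alkenes.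

Step 15
Reactants: 19 acetonide allylic alcohol
Product: 20 acetonide enone (C3 ketone, C4=C5)
Conditions: Dess–Martin periodinane, NaHCO3, CH2Cl2, 0 to 23 °C
Reagents that add atoms: none
Why: Dess–Martin oxidation restores the cyclohexenone, in which C2 is the only enolisable position because C4 is trigonal and C6 is quaternary.

Step 16
Reactants: 20 acetonide enone; 21 allyl bromide
Product: 23 2-allyl enone (allyl on the lower face, cis to the C1 CH2O arm and trans to the chain), via lithium dienolate 22 (not isolated)
Conditions: LiN(i-Pr)2, THF, −78 °C; then 21, DMPU, −78 to −40 °C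
Reagents that add atoms: none
Why: Kinetic α′-deprotonation gives the cross-conjugated lithium dienolate, whose SN2 allylation at C2 should occur anti to the C1 chain and the C6 methyl, which together screen the upper face (the lower face carries only the flatter dioxane ring), so the new stereocentre has the allyl group trans to the chain.

Step 17
Reactants: 23 2-allyl enone
Product: 25 2-allyl cyclohexanone (C4–C5 saturated), via copper enolate 24 (not isolated)
Conditions: [(Ph3P)CuH]6, benzene, 23 °C; then aq. NH4Cl
Reagents that add atoms: none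
Why: Conjugate reduction with Stryker's reagent delivers hydride to the unsubstituted β-carbon C5 only and should leave the ketone, the terminal alkene, the trisubstituted alkenes and the C2 centre untouched.

Step 18
Reactants: 25 2-allyl cyclohexanone
Product: 27 2-(3-hydroxypropyl) cyclohexanone, via pinacol boronate 26 (not isolated)
Conditions: pinacolborane, RhCl(PPh3)3 (cat.), THF, 23 °C; then NaBO3·4H2O, THF/H2O
Reagents that add atoms: sodium perborate, [Na+].[Na+].O[B-]1(O)OO[B-](O)(O)OO1
Why: Rhodium-catalysed hydroboration is chemoselective for the monosubstituted alkene over the ketone and the trisubstituted alkenes and gives the terminal boronate, which mild perborate oxidation converts to the primary alcohol without epimerising C2.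

Step 19
Reactants: 27 2-(3-hydroxypropyl) cyclohexanone; 28 2-(diethoxyphosphoryl)propanoic acid
Product: 29 2-(diethoxyphosphoryl)propanoate ester of 27 (epimers at the phosphonate carbon)
Conditions: DCC, DMAP (cat.), CH2Cl2, 0 to 23 °C
Reagents that add atoms: none
Why: Steglich esterification acylates the only free hydroxyl and so tethers the three-carbon enal precursor to the C2 side chain.

Step 20
Reactants: 29 phosphonopropionate ester
Product: 30 eight-membered (Z)-α-methyl-α,β-unsaturated lactone fused at C2–C3, acetonide intact
Conditions: LiCl, i-Pr2NEt, MeCN (0.002 M), 23 to 50 °C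
Reagents that add atoms: none
Why: Intramolecular Horner–Wadsworth–Emmons olefination under Masamune–Roush conditions closes the lactone, and because an eight-membered ring can hold only a cis double bond the carbonyl carbon is forced onto the C2 side of the new tetrasubstituted alkene (Z), while the weak base should spare the C2 centre.

Step 21
Reactants: 30 lactone acetonide
Product: 31 lactone diol (free C1 CH2OH and C6 OH)
Conditions: pyridinium p-toluenesulfonate, MeOH, 23 to 40 °C
Reagents that add atoms: none
Why: Acid-catalysed acetal exchange removes the acetonide while the enoate is still a lactone, so that the final enal never meets acid.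

Step 22
Reactants: 31 lactone diol
Product: 32 tetraol with (Z)-allylic primary alcohol
Conditions: i-Bu2AlH (excess), CH2Cl2, −78 to 0 °C; Rochelle salt work-up
Reagents that add atoms: none
Why: DIBAL reduction opens the unsaturated lactone by 1,2-addition through the lactol to the allylic alcohol and frees the 3-hydroxypropyl chain without touching the alkene geometry.

Step 23
Reactants: 32 tetraol
Product: 33 target, (2Z)-2-[(2S,3R,4R)-4-hydroxy-3-(hydroxymethyl)-2-(3-hydroxypropyl)-4-methyl-3-homofarnesylcyclohexylidene]propanal
Conditions: MnO2, CH2Cl2, 23 °C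
Reagents that add atoms: none
Why: MnO2 oxidises only the allylic primary alcohol, the two saturated primary alcohols and the tertiary alcohol being inert, and should give the Z-enal under neutral conditions.

Compound list
1 | p-cresol | Cc1ccc(O)cc1 | starting material
2 | ethylene glycol | OCCO | starting material
3 | 4-(2-hydroxyethoxy)-4-methylcyclohexa-2,5-dien-1-one | CC1(OCCO)C=CC(=O)C=C1 | intermediate
4 | 2-[(1-methyl-4-oxocyclohexa-2,5-dien-1-yl)oxy]acetaldehyde | CC1(OCC=O)C=CC(=O)C=C1 | intermediate
5 | (3aS,7aR)-7a-methyl-3a,4-dihydro-1-benzofuran-3,5(2H,7aH)-dione | O=C1CO[C@]2(C)C=CC(=O)C[C@H]12 | intermediate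
6 | (4aS,8aR)-8a-methyl-4a,5-dihydro-4H-1,3-benzodioxine-4,6(8aH)-dione | O=C1OCO[C@]2(C)C=CC(=O)C[C@H]12 | intermediate
7 | (4aS,6R,8aR)-6-hydroxy-8a-methyl-4a,5,6,8a-tetrahydro-4H-1,3-benzodioxin-4-one | O=C1OCO[C@]2(C)C=C[C@H](O)C[C@H]12 | intermediate
8 | (4aS,6R,8aR)-6-[(tert-butyldimethylsilyl)oxy]-8a-methyl-4a,5,6,8a-tetrahydro-4H-1,3-benzodioxin-4-one | O=C1OCO[C@]2(C)C=C[C@H](O[Si](C)(C)C(C)(C)C)C[C@H]12 | intermediate
9 | (2E,6E)-farnesol | CC(C)=CCC/C(C)=C/CC/C(C)=C/CO | starting material
10 | (2E,6E)-farnesal | CC(C)=CCC/C(C)=C/CC/C(C)=C/C=O | intermediate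
11 | (3E,7E)-4,8,12-trimethyltrideca-1,3,7,11-tetraene | CC(C)=CCC/C(C)=C/CC/C(C)=C/C=C | intermediate
12 | bis(3-methylbutan-2-yl)(homofarnesyl)borane | CC(C)=CCC/C(C)=C/CC/C(C)=C/CCB(C(C)C(C)C)C(C)C(C)C | intermediate
13 | (3E,7E)-4,8,12-trimethyltrideca-3,7,11-trien-1-ol | CC(C)=CCC/C(C)=C/CC/C(C)=C/CCO | intermediate
14 | (3E,7E)-1-iodo-4,8,12-trimethyltrideca-3,7,11-triene | CC(C)=CCC/C(C)=C/CC/C(C)=C/CCI | intermediate
15 | lithium enolate of 8 | [Li]OC1=C2C[C@@H](O[Si](C)(C)C(C)(C)C)C=C[C@@]2(C)OCO1 | intermediate
16 | cis-fused 4a-homofarnesyl dioxanone silyl ether | CC(C)=CCC/C(C)=C/CC/C(C)=C/CC[C@@]12C(=O)OCO[C@]1(C)C=C[C@H](O[Si](C)(C)C(C)(C)C)C2 | intermediate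
17 | silyloxy cyclohexene diol | CC(C)=CCC/C(C)=C/CC/C(C)=C/CC[C@]1(CO)C[C@@H](O[Si](C)(C)C(C)(C)C)C=C[C@@]1(C)O | intermediate
18 | acetonide silyl ether | CC(C)=CCC/C(C)=C/CC/C(C)=C/CC[C@@]12COC(C)(C)O[C@]1(C)C=C[C@H](O[Si](C)(C)C(C)(C)C)C2 | intermediate
19 | acetonide allylic alcohol | CC(C)=CCC/C(C)=C/CC/C(C)=C/CC[C@@]12COC(C)(C)O[C@]1(C)C=C[C@H](O)C2 | intermediate
20 | acetonide enone | CC(C)=CCC/C(C)=C/CC/C(C)=C/CC[C@@]12COC(C)(C)O[C@]1(C)C=CC(=O)C2 | intermediate
21 | allyl bromide | C=CCBr | starting material
22 | lithium dienolate of 20 | CC(C)=CCC/C(C)=C/CC/C(C)=C/CC[C@@]12COC(C)(C)O[C@]1(C)C=CC(O[Li])=C2 | intermediate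
23 | 2-allyl enone | CC(C)=CCC/C(C)=C/CC/C(C)=C/CC[C@@]12COC(C)(C)O[C@]1(C)C=CC(=O)[C@@H]2CC=C | intermediate
24 | copper enolate of 25 | CC(C)=CCC/C(C)=C/CC/C(C)=C/CC[C@@]12COC(C)(C)O[C@]1(C)CC=C(O[Cu])[C@@H]2CC=C | intermediate
25 | 2-allyl cyclohexanone | CC(C)=CCC/C(C)=C/CC/C(C)=C/CC[C@@]12COC(C)(C)O[C@]1(C)CCC(=O)[C@@H]2CC=C | intermediate
26 | pinacol boronate | CC(C)=CCC/C(C)=C/CC/C(C)=C/CC[C@@]12COC(C)(C)O[C@]1(C)CCC(=O)[C@@H]2CCCB3OC(C)(C)C(C)(C)O3 | intermediate
27 | 2-(3-hydroxypropyl) cyclohexanone | CC(C)=CCC/C(C)=C/CC/C(C)=C/CC[C@@]12COC(C)(C)O[C@]1(C)CCC(=O)[C@@H]2CCCO | intermediate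
28 | 2-(diethoxyphosphoryl)propanoic acid | CCOP(=O)(OCC)C(C)C(=O)O | starting material
29 | phosphonopropionate ester | CC(C)=CCC/C(C)=C/CC/C(C)=C/CC[C@@]12COC(C)(C)O[C@]1(C)CCC(=O)[C@@H]2CCCOC(=O)C(C)P(=O)(OCC)OCC | intermediate
30 | eight-membered (Z)-lactone acetonide | CC(C)=CCC/C(C)=C/CC/C(C)=C/CC[C@@]12COC(C)(C)O[C@]1(C)CC/C(=C(\C)C(=O)OCCC3)[C@@H]23 | intermediate
31 | lactone diol | CC(C)=CCC/C(C)=C/CC/C(C)=C/CC[C@]1(CO)[C@H]2CCCOC(=O)C(/C)=C2/CC[C@@]1(C)O | intermediate
32 | tetraol | CC(C)=CCC/C(C)=C/CC/C(C)=C/CC[C@]1(CO)[C@@H](CCCO)/C(=C(/C)CO)CC[C@@]1(C)O | intermediate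
33 | target | CC(C)=CCC/C(C)=C/CC/C(C)=C/CC[C@]1(CO)[C@@H](CCCO)/C(=C(/C)C=O)CC[C@@]1(C)O | target

Total step count: 23. Longest linear sequence: 19 steps (steps 1–6 and 11–23 from p-cresol); the side-chain branch is steps 7–10.

Steps most likely to fail

Step 11. The unactivated homoallylic iodide may react too slowly with the hindered enolate, which can then decay by β-elimination of the ring oxygen or deprotonate the iodide, and the electrophile may enter anti to the angular methyl to give the trans-fused C1 epimer.

Step 20. Closure of the eight-membered ring may be slower than intermolecular olefination, giving oligomers, and prolonged exposure to base may epimerise the ketone α-centre C2 before cyclisation. The fallback sets out from 27 and returns at 30. Acylation with 2-bromopropanoyl bromide and pyridine gives the α-bromo ester F1. SmI2 in dilute THF effects an intramolecular Reformatsky addition to the ketone, a reaction that closes medium-ring lactones through a samarium-chelated transition state, to give the β-hydroxy lactone F2. Dehydration with the Burgess reagent (followed by DBU if the double bond first forms out of conjugation) gives 30, the ring again permitting only the cis alkene.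

Step 16. Facial selectivity at C2 may be poor, or O-allylation and proton exchange between enolate and product may lead to mixtures. The fallback sets out from 20 and returns at 23. Dienolate 22 (LiN(SiMe3)2, TMEDA) is trapped on oxygen with allyl chloroformate to give the allyl dienol carbonate F3. Pd2(dba)3 with a chiral phosphinooxazoline ligand (t-Bu-PHOX, antipode matched to the substrate bias) then effects decarboxylative Tsuji–Trost allylation at C2 under catalyst control and without free base, giving 23.

Further compounds
F1 | step 20 | 2-bromopropanoate ester of 27 | CC(C)=CCC/C(C)=C/CC/C(C)=C/CC[C@@]12COC(C)(C)O[C@]1(C)CCC(=O)[C@@H]2CCCOC(=O)C(C)Br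
F2 | step 20 | eight-membered β-hydroxy lactone | CC(C)=CCC/C(C)=C/CC/C(C)=C/CC[C@@]12COC(C)(C)O[C@]1(C)CCC3(O)C(C)C(=O)OCCC[C@H]23
F3 | step 16 | allyl dienol carbonate of 20 | CC(C)=CCC/C(C)=C/CC/C(C)=C/CC[C@@]12COC(C)(C)O[C@]1(C)C=CC(OC(=O)OCC=C)=C2
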